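The ester between the two halves is made last, by carboxylate opening of a spiro-epoxide. The lactone half rests on one disconnection: its cyclohexane (C10 carbinol, C1 lactone α-carbon, C6 allylic CH, C7 isopropyl-bearing CH, C8 and C9 methylenes) hides a β-keto ester (oxygen on C10 β to the C2 carbonyl on C1) and a masked acetyl on C7. A base-mediated double Michael annulation joins a vinyl β-keto ester (C8, C9, C10, C1, C2) to a glyceraldehyde-derived enone (C6, C7) and closes the ring at C7–C8, setting C6 and C7 in one operation. The other half comes from (R)-cryptone by conjugate addition and enolate triflation.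

Key step: step 2

Remarks.
- Atom labels, lactone half: C1 lactone α-CH, C2 lactone C=O, C3 OCH2, C4 =C(CO2H), C5 =CH, C6 allylic ring CH, C7 CH(iPr), C8 and C9 ring CH2, C10 C(OH), C14 CH2O on C10, C15 CO2H. Primed labels are the same positions in the other half.
- As drawn, the CH(iPr)–CH pairs of the two halves have opposite absolute sense, so the halves are made from separate chiral sources.
- Compounds 1, 3, 19, 20, the phosphoranes and (tributylstannyl)methanol are assumed purchasable.

Step 1
Reactants: 1 (R)-2,2-dimethyl-1,3-dioxolane-4-carbaldehyde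
Product: 2 (S,E)-4-(2,2-dimethyl-1,3-dioxolan-4-yl)but-3-en-2-one
Conditions: Ph3P=CHC(O)CH3, CH2Cl2, rt
Reagents that add atoms: 1-(triphenylphosphoranylidene)propan-2-one, CC(=O)C=P(c1ccccc1)(c1ccccc1)c1ccccc1
Why: Wittig olefination with a stabilised ylide should give the (E)-enone under neutral conditions that leave the α-alkoxy stereocentre untouched.

Step 2
Reactants: 2 (S,E)-4-(2,2-dimethyl-1,3-dioxolan-4-yl)but-3-en-2-one; 3 methyl 5-methoxy-3-oxopentanoate
Product: 6 methyl (5R,6S)-5-acetyl-6-[(4S)-2,2-dimethyl-1,3-dioxolan-4-yl]-2-oxocyclohexane-1-carboxylate, via methyl 3-oxopent-4-enoate 4 (not isolated), via open-chain Michael adduct 5 (not isolated)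
Conditions: NaOMe (0.3 equiv), MeOH, 0 °C to 40 °C
Reagents that add atoms: none
Why: Methoxide unmasks the vinyl β-keto ester 4 from 3 by E1cB loss of methanol, its enolate carbon C1 adds to the enone β-carbon C6 to give 5, and the methyl-ketone enolate at C7 then adds to the vinyl ketone terminus C8, so the cyclohexane is closed by the C7–C8 bond. This is the known base-mediated double Michael (anionic [4+2]) annulation of 3-oxopent-4-enoates with enones, run here with the methoxy surrogate. The ring closes 6-endo-trig with respect to the vinyl ketone and exo with respect to the attacking enolate, through a chair transition state. C6 is set in the intermolecular addition by the dioxolane stereocentre (attack anti to the allylic C–O bond, the syn sense expected for soft carbon nucleophiles on (E)-γ-alkoxy enones); C7 is set by the chair closure and by equilibration α to the acetyl group, which should leave acetyl and dioxolanyl trans-diequatorial; C1 stays labile as a β-keto ester. The step needs Michael closure at C7–C8 to win over Robinson-type aldol attack of the acetyl methyl on C10; this should hold because the vinyl ketone is the most electrophilic site, C10 is deactivated within the enolised β-keto ester, and the reversible earlier steps drain into 6 as its stabilised enolate.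

Step 3
Reactants: 6 methyl (5R,6S)-5-acetyl-6-[(4S)-2,2-dimethyl-1,3-dioxolan-4-yl]-2-oxocyclohexane-1-carboxylate
Product: 7 methyl (5R,6S)-6-[(4S)-2,2-dimethyl-1,3-dioxolan-4-yl]-2-oxo-5-(prop-1-en-2-yl)cyclohexane-1-carboxylate
Conditions: Ph3PCH3Br (3.5 equiv), KOtBu (3.3 equiv), THF, 0 °C to rt
Reagents that add atoms: methyltriphenylphosphonium bromide, C[P+](c1ccccc1)(c1ccccc1)c1ccccc1.[Br-]
Why: In this Wittig methylenation the β-keto ester is protected in situ as its enolate, so only the acetyl carbonyl should react, and C7 stays in the trans (equatorial) arrangement.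

Step 4
Reactants: 7 methyl (5R,6S)-6-[(4S)-2,2-dimethyl-1,3-dioxolan-4-yl]-2-oxo-5-(prop-1-en-2-yl)cyclohexane-1-carboxylate
Product: 8 methyl (5S,6S)-6-[(4S)-2,2-dimethyl-1,3-dioxolan-4-yl]-2-oxo-5-(propan-2-yl)cyclohexane-1-carboxylate
Conditions: H2 (1 atm), Pd/C, EtOAc, rt
Reagents that add atoms: none
Why: Heterogeneous hydrogenation should saturate the 1,1-disubstituted alkene while the enolised β-keto ester and the acetal are inert; no stereocentre is formed.

Step 5
Reactants: 8 methyl (5S,6S)-6-[(4S)-2,2-dimethyl-1,3-dioxolan-4-yl]-2-oxo-5-(propan-2-yl)cyclohexane-1-carboxylate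
Product: 9 methyl (5S,6S)-6-[(4S)-2,2-dimethyl-1,3-dioxolan-4-yl]-5-(propan-2-yl)-2-(trifluoromethanesulfonyloxy)cyclohex-1-ene-1-carboxylate
Conditions: Tf2O, iPr2NEt, CH2Cl2, −78 °C
Reagents that add atoms: trifluoromethanesulfonic anhydride, O=S(=O)(OS(=O)(=O)C(F)(F)F)C(F)(F)F
Why: O-Sulfonylation of the β-keto ester enol should give the regiodefined C10=C1 enol triflate.

Step 6
Reactants: 9 methyl (5S,6S)-6-[(4S)-2,2-dimethyl-1,3-dioxolan-4-yl]-5-(propan-2-yl)-2-(trifluoromethanesulfonyloxy)cyclohex-1-ene-1-carboxylate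
Product: 10 methyl (5S,6S)-6-[(4S)-2,2-dimethyl-1,3-dioxolan-4-yl]-5-(propan-2-yl)-2-[(trimethylsilyl)methyl]cyclohex-1-ene-1-carboxylate
Conditions: Me3SiCH2MgCl, Pd(PPh3)4 (5 mol%), THF, 0 °C to rt
Reagents that add atoms: (trimethylsilyl)methylmagnesium chloride, C[Si](C)(C)C[Mg]Cl
Why: Kumada coupling of the enol triflate with a Grignard reagent lacking β-hydrogens should be fast enough at 0 °C to spare the hindered conjugated ester, and it installs C14 as an allylsilane.

Step 7
Reactants: 10 methyl (5S,6S)-6-[(4S)-2,2-dimethyl-1,3-dioxolan-4-yl]-5-(propan-2-yl)-2-[(trimethylsilyl)methyl]cyclohex-1-ene-1-carboxylate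
Product: 11 methyl (1S,2S,3S)-2-[(4S)-2,2-dimethyl-1,3-dioxolan-4-yl]-6-methylidene-3-(propan-2-yl)cyclohexane-1-carboxylate
Conditions: Bu4NF, AcOH, THF, −40 °C to 0 °C
Reagents that add atoms: none
Why: Fluoride-induced desilylation gives the ester dienolate, and kinetic α-protonation (deconjugative protodesilylation) should give the exocyclic C10=C14 alkene; C1 is set by protonation anti to the neighbouring C6 substituent, which places the ester cis to it.

Step 8
Reactants: 11 methyl (1S,2S,3S)-2-[(4S)-2,2-dimethyl-1,3-dioxolan-4-yl]-6-methylidene-3-(propan-2-yl)cyclohexane-1-carboxylate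
Product: 12 (1S,2S,3S)-2-[(4S)-2,2-dimethyl-1,3-dioxolan-4-yl]-6-methylidene-3-(propan-2-yl)cyclohexane-1-carboxylic acid
Conditions: Me3SnOH, 1,2-dichloroethane, 80 °C; then 1 M HCl
Reagents that add atoms: trimethyltin hydroxide, C[Sn](C)(C)O
Why: Near-neutral ester hydrolysis with Me3SnOH should free the acid without epimerising C1 or moving the β,γ-double bond into conjugation.

Step 9
Reactants: 12 (1S,2S,3S)-2-[(4S)-2,2-dimethyl-1,3-dioxolan-4-yl]-6-methylidene-3-(propan-2-yl)cyclohexane-1-carboxylic acid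
Product: 13 (1S,2S,3S)-2-formyl-6-methylidene-3-(propan-2-yl)cyclohexane-1-carboxylic acid
Conditions: H5IO6, EtOAc, rt
Reagents that add atoms: none
Why: Periodic acid should hydrolyse the terminal acetonide and cleave the glycol in one operation to the C5 aldehyde (in equilibrium with its lactol), leaving the alkene and the acid untouched.

Step 10
Reactants: 13 (1S,2S,3S)-2-formyl-6-methylidene-3-(propan-2-yl)cyclohexane-1-carboxylic acid
Product: 14 (1S,2S,3S)-2-[(Z)-2-bromo-3-tert-butoxy-3-oxoprop-1-en-1-yl]-6-methylidene-3-(propan-2-yl)cyclohexane-1-carboxylic acid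
Conditions: Ph3P=CHCO2tBu (2.5 equiv) and N-bromosuccinimide (2.5 equiv) premixed in CH2Cl2 at −20 °C, then 13, −20 °C to rt
Reagents that add atoms: tert-butyl (triphenylphosphoranylidene)acetate, CC(C)(C)OC(=O)C=P(c1ccccc1)(c1ccccc1)c1ccccc1; N-bromosuccinimide, O=C1CCC(=O)N1Br
Why: Wittig reaction of the α-bromo stabilised ylide should give the (Z)-α-bromo enoate (C6 trans to the ester), and premixing leaves no free brominating agent for the alkene or the acid.

Step 11
Reactants: 14 (1S,2S,3S)-2-[(Z)-2-bromo-3-tert-butoxy-3-oxoprop-1-en-1-yl]-6-methylidene-3-(propan-2-yl)cyclohexane-1-carboxylic acid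
Product: 15 (1S,2R,3S)-2-[(E)-3-tert-butoxy-2-(hydroxymethyl)-3-oxoprop-1-en-1-yl]-6-methylidene-3-(propan-2-yl)cyclohexane-1-carboxylic acid
Conditions: Bu3SnCH2OH, Pd(PPh3)4 (10 mol%), dioxane, 90 °C
Reagents that add atoms: (tributylstannyl)methanol, CCCC[Sn](CCCC)(CCCC)CO
Why: Stille coupling of the alkenyl bromide proceeds with retention of geometry, so the C3 hydroxymethyl group should end up cis to C6.

Step 12
Reactants: 15 (1S,2R,3S)-2-[(E)-3-tert-butoxy-2-(hydroxymethyl)-3-oxoprop-1-en-1-yl]-6-methylidene-3-(propan-2-yl)cyclohexane-1-carboxylic acid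
Product: 16 tert-butyl (E)-2-(hydroxymethyl)-3-[(1S,2R,3S,6R)-6-(iodomethyl)-8-oxo-3-(propan-2-yl)-7-oxabicyclo[4.2.0]octan-2-yl]prop-2-enoate
Conditions: I2, NaHCO3, MeCN/H2O, 0 °C, dark
Reagents that add atoms: iodine, II
Why: Kinetic iodolactonisation of the β,γ-unsaturated acid should give the cis-fused β-lactone by 4-exo attack of the carboxylate on the tertiary terminus C10; this sets C10 with its oxygen cis to C2 and CH2I trans, while the electron-poor enoate is inert.

Step 13
Reactants: 16 tert-butyl (E)-2-(hydroxymethyl)-3-[(1S,2R,3S,6R)-6-(iodomethyl)-8-oxo-3-(propan-2-yl)-7-oxabicyclo[4.2.0]octan-2-yl]prop-2-enoate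
Product: 18 tert-butyl ester of the spiro-epoxy ε-lactone (C10–C14 oxirane with O cis to C2; C1 S, C6 R, C7 S, C10 R), via iodohydrin lactone 17 (not isolated)
Conditions: Cs2CO3, MeCN, 0 °C to rt
Reagents that add atoms: none
Why: Strain-driven intramolecular acyl transfer from the β-lactone to the C3 alkoxide should form the seven-membered lactone, and the liberated C10 alkoxide then displaces iodide (3-exo-tet) to give the oxirane with retention at C10.

Step 14
Reactants: 19 3-methylbutanal; 20 but-3-en-2-one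
Product: 21 (R)-5-oxo-2-(propan-2-yl)hexanal
Conditions: (R)-2-[diphenyl(trimethylsilyloxy)methyl]pyrrolidine (10 mol%), ethyl 3,4-dihydroxybenzoate (20 mol%), neat, 4 °C
Reagents that add atoms: none
Why: In this enamine-catalysed Michael addition the diarylmethyl group shields one enamine face, so the (R)-catalyst should set the (R)-stereocentre.

Step 15
Reactants: 21 (R)-5-oxo-2-(propan-2-yl)hexanal
Product: 22 (R)-4-(propan-2-yl)cyclohex-2-en-1-one
Conditions: 0.1 M KOH (aq), Bu4NOH (cat.), Et2O/THF, reflux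
Reagents that add atoms: none
Why: Intramolecular aldol condensation of the methyl ketone onto the aldehyde should close the cyclohexenone without touching the stereocentre.

Step 16
Reactants: 22 (R)-4-(propan-2-yl)cyclohex-2-en-1-one
Product: 24 (3R,4R)-3-ethenyl-4-(propan-2-yl)cyclohex-1-en-1-yl trifluoromethanesulfonate, via bromomagnesium enolate 23 (not isolated)
Conditions: CH2=CHMgBr, CuBr·SMe2 (10 mol%), THF, −78 °C; then N-(5-chloropyridin-2-yl)triflimide, −78 °C to rt
Reagents that add atoms: vinylmagnesium bromide, C=C[Mg]Br; N-(5-chloropyridin-2-yl)-1,1,1-trifluoro-N-(trifluoromethanesulfonyl)methanesulfonamide, Clc1ccc(N(S(=O)(=O)C(F)(F)F)S(=O)(=O)C(F)(F)F)nc1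
Why: Copper-catalysed conjugate addition should occur anti to the adjacent isopropyl group (trans C6′/C7′), and the regiospecific enolate is trapped as the C10′=C1′ enol triflate.

Step 17
Reactants: 24 (3R,4R)-3-ethenyl-4-(propan-2-yl)cyclohex-1-en-1-yl trifluoromethanesulfonate
Product: 26 (1R,6R)-6-(propan-2-yl)-3-(trifluoromethanesulfonyloxy)cyclohex-2-ene-1-carbaldehyde, via ozonide 25 (not isolated)
Conditions: O3, CH2Cl2, −78 °C (Sudan red indicator); then PPh3
Reagents that add atoms: ozone, [O-][O+]=O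
Why: Ozonolysis should select the electron-rich vinyl group over the electron-poor enol triflate alkene; the aldehyde is used at once to limit epimerisation at C6′.

Step 18
Reactants: 26 (1R,6R)-6-(propan-2-yl)-3-(trifluoromethanesulfonyloxy)cyclohex-2-ene-1-carbaldehyde
Product: 27 methyl (Z)-2-bromo-3-[(1R,6R)-6-(propan-2-yl)-3-(trifluoromethanesulfonyloxy)cyclohex-2-en-1-yl]prop-2-enoate
Conditions: Ph3P=CHCO2Me and N-bromosuccinimide premixed in CH2Cl2 at −20 °C, then 26, −20 °C to rt
Reagents that add atoms: methyl (triphenylphosphoranylidene)acetate, COC(=O)C=P(c1ccccc1)(c1ccccc1)c1ccccc1; N-bromosuccinimide, O=C1CCC(=O)N1Br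
Why: The same Wittig reaction of an α-bromo stabilised ylide as in step 10 should give the (Z)-α-bromo enoate under neutral conditions.

Step 19
Reactants: 27 methyl (Z)-2-bromo-3-[(1R,6R)-6-(propan-2-yl)-3-(trifluoromethanesulfonyloxy)cyclohex-2-en-1-yl]prop-2-enoate
Product: 28 methyl (E)-2-(hydroxymethyl)-3-[(1R,6R)-3-(hydroxymethyl)-6-(propan-2-yl)cyclohex-2-en-1-yl]prop-2-enoate
Conditions: Bu3SnCH2OH (2.6 equiv), Pd(PPh3)4 (10 mol%), LiCl, dioxane, 90 °C
Reagents that add atoms: (tributylstannyl)methanol, CCCC[Sn](CCCC)(CCCC)CO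
Why: A double Stille coupling should replace both the alkenyl bromide and the enol triflate by hydroxymethyl groups with retention of alkene geometry.

Step 20
Reactants: 28 methyl (E)-2-(hydroxymethyl)-3-[(1R,6R)-3-(hydroxymethyl)-6-(propan-2-yl)cyclohex-2-en-1-yl]prop-2-enoate
Product: 29 (E)-2-(hydroxymethyl)-3-[(1R,6R)-3-(hydroxymethyl)-6-(propan-2-yl)cyclohex-2-en-1-yl]prop-2-enoic acid
Conditions: LiOH, THF/H2O, rt; then 1 M HCl
Reagents that add atoms: lithium hydroxide, [Li+].[OH-]
Why: Saponification of the methyl enoate should free the acid; the allylic alcohols and alkenes are stable to aqueous hydroxide.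

Step 21
Reactants: 18 tert-butyl ester of the spiro-epoxy ε-lactone; 29 (E)-2-(hydroxymethyl)-3-[(1R,6R)-3-(hydroxymethyl)-6-(propan-2-yl)cyclohex-2-en-1-yl]prop-2-enoic acid
Product: 30 tert-butyl ester (at C15) of the target dimer
Conditions: Cs2CO3 (0.3 equiv), DMF, 60 °C
Reagents that add atoms: none
Why: The cesium carboxylate should open the 2,2-disubstituted oxirane by SN2 attack at the unhindered C14 methylene, leaving C10 untouched; the free alcohols of 29 are far weaker nucleophiles.

Step 22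
Reactants: 30 tert-butyl ester (at C15) of the target dimer
Product: 31 CNP0361406.3
Conditions: CF3CO2H/CH2Cl2 (1:4), 0 °C
Reagents that add atoms: none
Why: Acidolysis of the tert-butyl ester by loss of 2-methylpropene should free the C15 acid without hydrolysing the lactone or the inter-half ester.

Compound list
1 | (R)-2,2-dimethyl-1,3-dioxolane-4-carbaldehyde | O=C[C@H]1COC(C)(C)O1 | starting material
2 | (S,E)-4-(2,2-dimethyl-1,3-dioxolan-4-yl)but-3-en-2-one | CC(=O)/C=C/[C@H]1COC(C)(C)O1 | intermediate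
3 | methyl 5-methoxy-3-oxopentanoate | COCCC(=O)CC(=O)OC | starting material
4 | methyl 3-oxopent-4-enoate | C=CC(=O)CC(=O)OC | intermediate (not isolated)
5 | methyl (3S)-3-[(4S)-2,2-dimethyl-1,3-dioxolan-4-yl]-5-oxo-2-(prop-2-enoyl)hexanoate (C2 labile) | C=CC(=O)C(C(=O)OC)[C@H](CC(C)=O)[C@H]1COC(C)(C)O1 | intermediate (not isolated)
6 | methyl (5R,6S)-5-acetyl-6-[(4S)-2,2-dimethyl-1,3-dioxolan-4-yl]-2-oxocyclohexane-1-carboxylate (C1 labile, keto/enol) | O=C1CC[C@@H](C(C)=O)[C@H]([C@H]2COC(C)(C)O2)C1C(=O)OC | intermediate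
7 | methyl (5R,6S)-6-[(4S)-2,2-dimethyl-1,3-dioxolan-4-yl]-2-oxo-5-(prop-1-en-2-yl)cyclohexane-1-carboxylate | O=C1CC[C@@H](C(C)=C)[C@H]([C@H]2COC(C)(C)O2)C1C(=O)OC | intermediate
8 | methyl (5S,6S)-6-[(4S)-2,2-dimethyl-1,3-dioxolan-4-yl]-2-oxo-5-(propan-2-yl)cyclohexane-1-carboxylate | O=C1CC[C@@H](C(C)C)[C@H]([C@H]2COC(C)(C)O2)C1C(=O)OC | intermediate
9 | methyl (5S,6S)-6-[(4S)-2,2-dimethyl-1,3-dioxolan-4-yl]-5-(propan-2-yl)-2-(trifluoromethanesulfonyloxy)cyclohex-1-ene-1-carboxylate | COC(=O)C1=C(OS(=O)(=O)C(F)(F)F)CC[C@@H](C(C)C)[C@@H]1[C@H]1COC(C)(C)O1 | intermediate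
10 | methyl (5S,6S)-6-[(4S)-2,2-dimethyl-1,3-dioxolan-4-yl]-5-(propan-2-yl)-2-[(trimethylsilyl)methyl]cyclohex-1-ene-1-carboxylate | COC(=O)C1=C(C[Si](C)(C)C)CC[C@@H](C(C)C)[C@@H]1[C@H]1COC(C)(C)O1 | intermediate
11 | methyl (1S,2S,3S)-2-[(4S)-2,2-dimethyl-1,3-dioxolan-4-yl]-6-methylidene-3-(propan-2-yl)cyclohexane-1-carboxylate | C=C1CC[C@@H](C(C)C)[C@H]([C@H]2COC(C)(C)O2)[C@@H]1C(=O)OC | intermediate
12 | (1S,2S,3S)-2-[(4S)-2,2-dimethyl-1,3-dioxolan-4-yl]-6-methylidene-3-(propan-2-yl)cyclohexane-1-carboxylic acid | C=C1CC[C@@H](C(C)C)[C@H]([C@H]2COC(C)(C)O2)[C@@H]1C(=O)O | intermediate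
13 | (1S,2S,3S)-2-formyl-6-methylidene-3-(propan-2-yl)cyclohexane-1-carboxylic acid | C=C1CC[C@@H](C(C)C)[C@H](C=O)[C@@H]1C(=O)O | intermediate
14 | (1S,2S,3S)-2-[(Z)-2-bromo-3-tert-butoxy-3-oxoprop-1-en-1-yl]-6-methylidene-3-(propan-2-yl)cyclohexane-1-carboxylic acid | C=C1CC[C@@H](C(C)C)[C@H](/C=C(\Br)C(=O)OC(C)(C)C)[C@@H]1C(=O)O | intermediate
15 | (1S,2R,3S)-2-[(E)-3-tert-butoxy-2-(hydroxymethyl)-3-oxoprop-1-en-1-yl]-6-methylidene-3-(propan-2-yl)cyclohexane-1-carboxylic acid | C=C1CC[C@@H](C(C)C)[C@H](/C=C(\CO)C(=O)OC(C)(C)C)[C@@H]1C(=O)O | intermediate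
16 | tert-butyl (E)-2-(hydroxymethyl)-3-[(1S,2R,3S,6R)-6-(iodomethyl)-8-oxo-3-(propan-2-yl)-7-oxabicyclo[4.2.0]octan-2-yl]prop-2-enoate | IC[C@@]12CC[C@@H](C(C)C)[C@H](/C=C(\CO)C(=O)OC(C)(C)C)[C@@H]1C(=O)O2 | intermediate
17 | iodohydrin ε-lactone: lactone half as its C15 tert-butyl ester with CH2I in place of the acyloxymethyl group (C1 S, C6 R, C7 S, C10 R) | IC[C@@]1(O)CC[C@@H](C(C)C)[C@@H]2C=C(C(=O)OC(C)(C)C)COC(=O)[C@@H]21 | intermediate (not isolated)
18 | spiro-epoxy ε-lactone, C15 tert-butyl ester (C10–C14 oxirane, O cis to C2; C1 S, C6 R, C7 S, C10 R) | O1C[C@]12CC[C@@H](C(C)C)[C@@H]3C=C(C(=O)OC(C)(C)C)COC(=O)[C@@H]32 | intermediate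
19 | 3-methylbutanal | CC(C)CC=O | starting material
20 | but-3-en-2-one | CC(=O)C=C | starting material
21 | (R)-5-oxo-2-(propan-2-yl)hexanal | CC(C)[C@H](C=O)CCC(C)=O | intermediate
22 | (R)-4-(propan-2-yl)cyclohex-2-en-1-one ((R)-cryptone) | CC(C)[C@H]1CCC(=O)C=C1 | intermediate
23 | bromomagnesium (3R,4R)-3-ethenyl-4-(propan-2-yl)cyclohex-1-en-1-olate | CC(C)[C@H]1CCC(O[Mg]Br)=C[C@@H]1C=C | intermediate (not isolated)
24 | (3R,4R)-3-ethenyl-4-(propan-2-yl)cyclohex-1-en-1-yl trifluoromethanesulfonate | CC(C)[C@H]1CCC(OS(=O)(=O)C(F)(F)F)=C[C@@H]1C=C | intermediate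
25 | 1,2,4-trioxolane (ozonide) formed from the vinyl group of 24 | CC(C)[C@H]1CCC(OS(=O)(=O)C(F)(F)F)=C[C@@H]1C1OCOO1 | intermediate (not isolated)
26 | (1R,6R)-6-(propan-2-yl)-3-(trifluoromethanesulfonyloxy)cyclohex-2-ene-1-carbaldehyde | CC(C)[C@H]1CCC(OS(=O)(=O)C(F)(F)F)=C[C@@H]1C=O | intermediate
27 | methyl (Z)-2-bromo-3-[(1R,6R)-6-(propan-2-yl)-3-(trifluoromethanesulfonyloxy)cyclohex-2-en-1-yl]prop-2-enoate | CC(C)[C@H]1CCC(OS(=O)(=O)C(F)(F)F)=C[C@@H]1/C=C(\Br)C(=O)OC | intermediate
28 | methyl (E)-2-(hydroxymethyl)-3-[(1R,6R)-3-(hydroxymethyl)-6-(propan-2-yl)cyclohex-2-en-1-yl]prop-2-enoate | CC(C)[C@H]1CCC(CO)=C[C@@H]1/C=C(\CO)C(=O)OC | intermediate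
29 | (E)-2-(hydroxymethyl)-3-[(1R,6R)-3-(hydroxymethyl)-6-(propan-2-yl)cyclohex-2-en-1-yl]prop-2-enoic acid | CC(C)[C@H]1CCC(CO)=C[C@@H]1/C=C(\CO)C(=O)O | intermediate
30 | C15 tert-butyl ester of the target dimer | CC(C)[C@H]1CCC(CO)=C[C@@H]1/C=C(\CO)C(=O)OC[C@@]1(O)CC[C@@H](C(C)C)[C@@H]2C=C(C(=O)OC(C)(C)C)COC(=O)[C@@H]21 | intermediate
31 | CNP0361406.3 | CC(C)[C@H]1CCC(CO)=C[C@@H]1/C=C(\CO)C(=O)OC[C@@]1(O)CC[C@@H](C(C)C)[C@@H]2C=C(C(=O)O)COC(=O)[C@@H]21 | target

Total step count: 22. Longest linear sequence: 15 steps (steps 1 to 13, then 21 and 22).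

Steps most likely to fail

Step 2. Aldol closure through the acetyl methyl group (Robinson-type) may compete with the C7–C8 Michael closure, and reversible Michael addition under methoxide may erode the facial selectivity at C6. The fallback sets out from 2. The vinyl β-keto ester 4 is made separately and isolated: the lithium enolate of methyl acetate adds to acrolein to give methyl 3-hydroxypent-4-enoate F1, which is oxidised with MnO2. Compound 4 is then combined with 2 under primary-amine catalysis (9-amino-9-deoxy-epi-quinidine as its trifluoroacetate salt, toluene, rt). The enone is activated as its iminium ion, the first Michael addition delivers the C7 enamine directly, and this enamine closes the ring at C8. The cinchona amine pseudoenantiomer is chosen to reinforce the dioxolane bias, and hydrolysis of the catalyst returns to the route at 6.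

Step 7. Protonation of the dienolate at C14 would restore conjugation, and protonation of C1 from the wrong face would give the C1 epimer. The fallback sets out from 9. Stille coupling with (tributylstannyl)methanol (Pd(PPh3)4, LiCl, dioxane, 90 °C) gives the hydroxymethyl enoate F2, which lactonises on mild acid treatment to the butenolide F3. Dissolving-metal reduction (Li, NH3/THF, −78 °C, then solid NH4Cl) cleaves the allylic C14–O bond of the unsaturated lactone, and the carboxylate dienolate is protonated at C1 under a different counter-ion and proton source. This gives the acid directly, so the fallback comes back at 12 and also replaces step 8.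

Step 13. Acyl transfer to the C3 alkoxide through a seven-membered transition state may be too slow, so that the β-lactone is consumed by intermolecular opening or by loss of CO2. The fallback sets out from 16. LiOH (THF/H2O, 0 °C) opens the β-lactone by acyl–oxygen cleavage and the liberated C10 alkoxide closes the oxirane, giving the epoxy hydroxy acid F4. Lactonisation of F4 with 2-methyl-6-nitrobenzoic anhydride, DMAP and Et3N at high dilution in CH2Cl2 forms the seven-membered lactone and returns to the route at 18.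

Further compounds
F1 | step 2 | methyl 3-hydroxypent-4-enoate | C=CC(O)CC(=O)OC
F2 | step 7 | methyl (5S,6S)-6-[(4S)-2,2-dimethyl-1,3-dioxolan-4-yl]-2-(hydroxymethyl)-5-(propan-2-yl)cyclohex-1-ene-1-carboxylate | COC(=O)C1=C(CO)CC[C@@H](C(C)C)[C@@H]1[C@H]1COC(C)(C)O1
F3 | step 7 | butenolide: (4S,5S)-4-[(4S)-2,2-dimethyl-1,3-dioxolan-4-yl]-5-(propan-2-yl)-4,5,6,7-tetrahydro-2-benzofuran-1(3H)-one (C6/C7 trans) | O=C1OCC2=C1[C@@H]([C@H]1COC(C)(C)O1)[C@H](C(C)C)CC2
F4 | step 13 | epoxy hydroxy acid: C10–C14 oxirane, free C2 acid and free C3 alcohol, C15 tert-butyl ester (C1 S, C6 R, C7 S, C10 R) | O1C[C@]12CC[C@@H](C(C)C)[C@H](/C=C(\CO)C(=O)OC(C)(C)C)[C@@H]2C(=O)O
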